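## Analysis of the target

Target 28 is a C42 stilbenoid made of two trans-2,3-diaryl-2,3-dihydrobenzofurans. The first unit (O1, C2, C3, C3a–C7a; benzo ring = ring A) carries a hydroxyl at C4, the (E)-4-hydroxystyryl arm (ring C) at C6, a 4-hydroxyphenyl group (ring D) at C2, and at C3 the benzo ring of the second unit (ring B), joined through C6'. The second unit (primed atoms) carries a hydroxyl at C4', the catechol (ring E) at C2' and the 3,5-dihydroxyphenyl group (ring F) at C3'. There are four stereocentres in two trans pairs, (2R,3R) and (2'S,3'S). C3 sits on C6', para to C3a' across the flat ring B, so neither pair can steer the other and each must be set by its own reagent control. Sensitive groups are the eight phenols (the catechol above all), the E-stilbene, the two benzylic aryl ether bonds O1–C2 and O1'–C2' (each next to a para-oxygenated aryl, hence acid-labile) and the doubly benzylic C3–H and C3'–H. The difficulty lies in building two near-identical heterocycles of opposite absolute sense and joining them through an sp3–sp2 bond without losing either trans relationship. The strategy rests on the sequence O1'–C2'(ring E)–C3'(carbon substituent, trans)–C3a' of the ring B unit. This is the O1–C2(aryl)–C3 fragment of a flavanone after the carbonyl carbon C4 has been pushed out of the ring onto C3. The extruded carbon is then a carboxyl handle that can be exchanged for ring F. The ring A unit (O1–C2(ring D)–C3(ring B)) shows the same pattern, so the same logic serves both halves.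

## Retrosynthetic reasoning

Target 28 is traced back to its octamethyl ether 27 by cutting the eight O–CH3 bonds. Methyl ethers are chosen because they survive strong acid, a trivalent iodine oxidant, organolithium and organozinc reagents and palladium catalysis; one cleavage operation then ends the synthesis.

In 27 the C6–vinyl bond is cut, giving aryl bromide 25 and 4-methoxystyrene 26. The stilbene is introduced last among the carbon–carbon bonds because an electron-rich stilbene would not survive the oxidative key step and is best kept out of the radical couplings. The forward reaction is a Heck coupling at a bromide flanked by two hydrogens.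

In 25 the C3–C6' bond between the two heterocycles is cut. This divides the molecule into two dihydrobenzofurans of the same type: the ring A unit as redox-active ester 22, and the ring B unit as bromide 16, used as its zinc derivative 24 via aryllithium 23. The cut is made here because C3 then carries a carboxyl group, exactly what the ring contraction leaves behind. The forward decarboxylative arylation must deliver ring B to the C3 radical on the face away from ring D; the absolute sense of each half is already fixed before the union.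

In 16 the C3'–ring F bond is cut in the same way, giving redox-active ester 12 and 1-bromo-3,5-dimethoxybenzene 13 (used as Grignard 14 and diarylzinc 15). The ring B bromide has to pass through this coupling untouched, which points to iron rather than nickel or palladium catalysis.

Esters 12 and 22 go back through acids 11 and 21 to methyl esters 10 and 20; only the carboxyl oxidation level and activation change.

Ester 10 is traced to flavanone 8 by reinserting the ester carbon between C3' and C3a', that is, by cutting C3'–C3a' and reconnecting C4–C4a of a chroman-4-one. This is the key disconnection: the five-membered ring, the trans C3' centre and the carboxyl handle all come from one oxidative 1,2-shift on enol ether 9, while the C2 centre of 8 is carried through. Ester 20 comes from flavanone 18 (via 19) in the same way.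

Flavanones 8 and 18 are cut at the C2–aryl bond, giving one common chromone 6 and the boronic acids 7 and 17. A catalytic asymmetric conjugate addition sets C2' as S with one ligand enantiomer and C2 as R with the other. These two steps are the only source of absolute configuration in the route.

Chromone 6 is opened to the ortho-hydroxyacetophenone 4 (through enaminone 5), which comes from ketone 3 by a chelation-directed mono-demethylation, and 3 from aldehyde 1 via carbinol 2.

## Alternatives that were turned down

Alternative 1: Both furan rings are opened at O1–C2 and O1'–C2', leading back to an open-chain bis(4-hydroxybenzyl) hexaphenol A2. In the forward step Ag2O or DDQ would dehydrogenate both 4-hydroxybenzyl groups to para-quinone methides, and the flanking hydroxyls of rings A and B would add to them (5-exo-trig) to give the bis(dihydrobenzofuran) tetramethyl ether A1.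
- For it: both heterocycles close in one biomimetic operation. Each of rings A and B has two equivalent hydroxyls flanking the reacting carbon, so regiochemistry is not an issue. Only four methyl ethers are left to cleave, against eight in the chosen route; on this point the alternative is stronger.
- Against it: C3 and C3' of A2 are diarylmethine centres in an open chain with no neighbouring functional group, and their asymmetric construction has no simple solution. The ring D phenol has no ortho substituents, so its quinone methide is hard to generate and prone to polymerise. The oxidant would also find two free resorcinols, a guaiacol and two doubly benzylic C–H bonds.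
- Comparison: the chosen strategy gives up the step economy of the double closure. In return, every stereocentre is set on a rigid ring by a catalytic asymmetric addition or by a neighbouring centre, and the only oxidation is carried out on a fully methylated substrate.

Alternative 2: Ring A is cut at C3a–C4 and C7–C7a and assembled late from 3-styrylcyclobutenone A4 and siloxyalkyne A5, which already contains the whole ring B unit and the C2–C3 chain. Heating would open A4 to a vinylketene, which adds to the ynol ether; electrocyclic opening and closure then place the two alkyne carbons between the former carbonyl carbon and the former ring CH2. The product is the resorcinol monosilyl ether A3.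
- For it: the substitution pattern of ring A, including the styryl arm, is fixed by the mechanism, so no late Heck coupling is needed. The two ring A oxygens emerge differentiated. On these points it is as good as or better than the chosen route.
- Against it: A5 has a stereocentre that is propargylic and benzylic at once, next to a silyloxy-bearing carbon. It would have to be made by ynolate chemistry under strongly basic conditions, which invite epimerisation and elimination. After the annulation the furan ring must still be closed by ionising the benzylic silyl ether of A3, and two silyl groups removed. The catechol-bearing dihydrobenzofuran inside A5 still needs its own synthesis.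
- Comparison: the chosen route builds both heterocycles from one chromone by the same four operations and is clearly shorter. It does not need the thermal cascade or the fragile ynol ether.

Alternative 3: Ring B and its furan ring are cut together into diyne A7 (a terminal ynol ether tethered through C2' and C3' to an alkynylboronate) and the 3-ethynyl dihydrobenzofuran A8. Cp*RuCl(cod), a divalent ruthenium complex, would first join the two alkynes of A7 (C3a'–C7a', closing the furan ring) and then insert the alkyne of A8 (C6'–C7' and C4'–C5'), giving the pinacol boronate A6. Oxidation of the boronate would supply the C4' oxygen.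
- For it: three carbon–carbon bonds and two rings in one atom-economical step, with a boronate placed exactly where the oxygen is needed. In bonds formed per step it is the strongest of all the strategies, the chosen one included.
- Against it: A7 is an ethynyl ether of a secondary benzylic alcohol, a class that fragments thermally to a ketene and an alkene, and it carries an anti diaryl stereodiad that must be set in an open chain. The regiochemistry of alkyne insertion rests on a steric bias alone. A8 still requires a stereodefined dihydrobenzofuran with a one-carbon handle at C3, which is what the ring contraction delivers, plus a homologation.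
- Comparison: the chosen strategy forms fewer bonds in its key step. It uses bench-stable intermediates, sets the stereocentres on rings, and uses one key reaction for both halves.

Key step: step 6

Remark: the ligand enantiomers written in steps 5 and 10 assume the facial preference known for cyclic enones; if the sense proves opposite, the two enantiomers are exchanged between these steps.

## Route

Step 1
Reactants: 1 4-bromo-2,6-dimethoxybenzaldehyde
Product: 2 1-(4-bromo-2,6-dimethoxyphenyl)ethan-1-ol (racemic)
Conditions: MeMgBr, THF, 0 °C; aq. NH4Cl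
Reagents that add atoms: methylmagnesium bromide, C[Mg]Br
Why: Grignard addition to the aldehyde; the aryl bromide is inert to MeMgBr at 0 °C, and the new carbinol centre is racemic and is erased in step 2.

Step 2
Reactants: 2 1-(4-bromo-2,6-dimethoxyphenyl)ethan-1-ol
Product: 3 1-(4-bromo-2,6-dimethoxyphenyl)ethan-1-one
Conditions: Dess–Martin periodinane, CH2Cl2, rt
Reagents that add atoms: none
Why: Dess–Martin oxidation of a hindered benzylic secondary alcohol to the methyl ketone under neutral conditions.

Step 3
Reactants: 3 1-(4-bromo-2,6-dimethoxyphenyl)ethan-1-one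
Product: 4 1-(4-bromo-2-hydroxy-6-methoxyphenyl)ethan-1-one
Conditions: BCl3, CH2Cl2, −78 to 0 °C; aq. HCl
Reagents that add atoms: none
Why: Chelation-directed ether cleavage: BCl3 bound between the carbonyl and one ortho-methoxy oxygen cleaves that methyl ether only, and the resulting aryloxyboron chelate ties up the ketone so that the second methoxy group should stay.

Step 4
Reactants: 4 1-(4-bromo-2-hydroxy-6-methoxyphenyl)ethan-1-one
Product: 6 7-bromo-5-methoxy-4H-chromen-4-one, via enaminone 5 (not isolated)
Conditions: Me2NCH(OMe)2, toluene, 100 °C; then conc. HCl, CH2Cl2, 40 °C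
Reagents that add atoms: N,N-dimethylformamide dimethyl acetal, COC(OC)N(C)C
Why: Enaminone chromone synthesis: the amide acetal condenses with the methyl ketone, and acid then drives addition of the phenol to the β-carbon with loss of dimethylamine.

Step 5
Reactants: 6 7-bromo-5-methoxy-4H-chromen-4-one; 7 3,4-dimethoxyphenylboronic acid
Product: 8 (2S)-7-bromo-2-(3,4-dimethoxyphenyl)-5-methoxy-2,3-dihydro-4H-chromen-4-one
Conditions: Pd(OCOCF3)2 (5 mol%), (R)-t-BuPyOx [(R)-4-tert-butyl-2-(pyridin-2-yl)-4,5-dihydrooxazole] (6 mol%), NH4PF6, H2O, ClCH2CH2Cl, 60 °C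
Reagents that add atoms: none
Why: Catalytic asymmetric conjugate addition of an arylboronic acid to a chromone: a cationic divalent palladium aryl species carrying the pyridine–oxazoline ligand inserts the C2=C3 bond on one face and the C-bound enolate is protonated, so the ligand sets C2 (the later C2') as S. No zerovalent palladium is formed, so the C7 bromide is not touched.

Step 6
Reactants: 8 (2S)-7-bromo-2-(3,4-dimethoxyphenyl)-5-methoxy-2,3-dihydro-4H-chromen-4-one
Product: 10 methyl (2S,3S)-6-bromo-2-(3,4-dimethoxyphenyl)-4-methoxy-2,3-dihydro-1-benzofuran-3-carboxylate, via C4 methyl enol ether 9 (not isolated)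
Conditions: PhI(OAc)2, H2SO4, HC(OMe)3, rt
Reagents that add atoms: trimethyl orthoformate, COC(OC)OC
Why: H2SO4 and HC(OMe)3 turn the C4 ketone of 8 into its dimethyl ketal and then the enol ether 9, whose C3 is attacked by the trivalent iodine of PhI(OAc)2 on the face away from the C2 aryl while methanol returns to C4. Iodobenzene then leaves from C3 as the ring B carbon C4a, anti-periplanar to the C3–I bond, shifts from C4 to C3; this forms the C3'–C3a' bond and leaves C4 as a dimethoxycarbenium ion that is demethylated to the methyl ester. The closest known reaction type is the oxidative ring contraction of flavanones to methyl trans-2-aryl-2,3-dihydrobenzofuran-3-carboxylates with PhI(OAc)2 or Tl(NO3)3 in trimethyl orthoformate. The furan ring is closed not by a cyclisation but by this 1,2-aryl shift through a bridged phenonium-type transition state, a six-to-five contraction of the pyranone ring. The new C3' centre ends trans to the ring E aryl: it is controlled by the C2' centre, kinetically through anti attack of the iodane followed by inversion at C3 on migration, and thermodynamically because the C3'–H next to the ester can equilibrate to the trans isomer. The step needs migration of C4a in preference to shift of the C2 aryl (isoflavone) and to loss of H-2 (flavone); the pseudo-equatorial C2 aryl places a trans C3–I bond pseudo-equatorial, anti to the C4–C4a ring bond and gauche to both the C2–aryl bond and H-2, and C4a, flanked by two oxygen-bearing carbons, is the better migrating group. The C2 configuration from step 5 must survive, which fast ketalisation secures by removing the carbonyl needed for retro-oxa-Michael ring opening; no bond to C2 is made or broken.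

Step 7
Reactants: 10 methyl (2S,3S)-6-bromo-2-(3,4-dimethoxyphenyl)-4-methoxy-2,3-dihydro-1-benzofuran-3-carboxylate
Product: 11 (2S,3S)-6-bromo-2-(3,4-dimethoxyphenyl)-4-methoxy-2,3-dihydro-1-benzofuran-3-carboxylic acid
Conditions: LiOH·H2O, THF/MeOH/H2O, rt; then aq. HCl
Reagents that add atoms: lithium hydroxide, [Li+].[OH-]
Why: Saponification at room temperature; the trans acid is the stable epimer, and the C3' configuration is in any case erased in step 9, so only the untouched C2' centre matters.

Step 8
Reactants: 11 (2S,3S)-6-bromo-2-(3,4-dimethoxyphenyl)-4-methoxy-2,3-dihydro-1-benzofuran-3-carboxylic acid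
Product: 12 1,3-dioxoisoindolin-2-yl (2S,3S)-6-bromo-2-(3,4-dimethoxyphenyl)-4-methoxy-2,3-dihydro-1-benzofuran-3-carboxylate
Conditions: N-hydroxyphthalimide, DIC, DMAP (cat.), CH2Cl2, rt
Reagents that add atoms: N-hydroxyphthalimide, O=C1c2ccccc2C(=O)N1O
Why: Carbodiimide esterification to the redox-active N-acyloxyphthalimide, which accepts one electron and fragments to CO2, phthalimide anion and the C3' radical.

Step 9
Reactants: 12 1,3-dioxoisoindolin-2-yl (2S,3S)-6-bromo-2-(3,4-dimethoxyphenyl)-4-methoxy-2,3-dihydro-1-benzofuran-3-carboxylate; 13 1-bromo-3,5-dimethoxybenzene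
Product: 16 (2S,3S)-6-bromo-2-(3,4-dimethoxyphenyl)-3-(3,5-dimethoxyphenyl)-4-methoxy-2,3-dihydro-1-benzofuran, via arylmagnesium bromide 14 (not isolated), via diarylzinc 15 (not isolated)
Conditions: 13, Mg, LiCl, THF, rt; ZnCl2 (0.5 equiv); then 12, Fe(acac)3 (20 mol%), dppBz [1,2-bis(diphenylphosphino)benzene] (24 mol%), THF/toluene, rt
Reagents that add atoms: none
Why: Iron-catalysed decarboxylative Negishi-type arylation of a redox-active ester: a low-valent aryl-iron species reduces 12, and the planar benzylic C3' radical recombines with aryl-iron on the face away from the ring E aryl, which sets C3' as S (trans). Iron–phosphine catalysts of this kind do not insert into aryl bromides, so the C6' bromide should be kept.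

Step 10
Reactants: 6 7-bromo-5-methoxy-4H-chromen-4-one; 17 4-methoxyphenylboronic acid
Product: 18 (2R)-7-bromo-5-methoxy-2-(4-methoxyphenyl)-2,3-dihydro-4H-chromen-4-one
Conditions: Pd(OCOCF3)2 (5 mol%), (S)-t-BuPyOx (6 mol%), NH4PF6, H2O, ClCH2CH2Cl, 60 °C
Reagents that add atoms: none
Why: The same asymmetric conjugate addition as in step 5 with the enantiomeric ligand, which sets C2 of the ring A unit as R.

Step 11
Reactants: 18 (2R)-7-bromo-5-methoxy-2-(4-methoxyphenyl)-2,3-dihydro-4H-chromen-4-one
Product: 20 methyl (2R,3R)-6-bromo-4-methoxy-2-(4-methoxyphenyl)-2,3-dihydro-1-benzofuran-3-carboxylate, via C4 methyl enol ether 19 (not isolated)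
Conditions: PhI(OAc)2, H2SO4, HC(OMe)3, rt
Reagents that add atoms: trimethyl orthoformate, COC(OC)OC
Why: Oxidative flavanone ring contraction as in step 6: the iodane adds to C3 of 19 and C4a shifts from C4 to C3 with loss of iodobenzene. The trans ester is set by the C2 centre through the same anti attack, inversion on migration and equilibration at C3.

Step 12
Reactants: 20 methyl (2R,3R)-6-bromo-4-methoxy-2-(4-methoxyphenyl)-2,3-dihydro-1-benzofuran-3-carboxylate
Product: 21 (2R,3R)-6-bromo-4-methoxy-2-(4-methoxyphenyl)-2,3-dihydro-1-benzofuran-3-carboxylic acid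
Conditions: LiOH·H2O, THF/MeOH/H2O, rt; then aq. HCl
Reagents that add atoms: lithium hydroxide, [Li+].[OH-]
Why: Saponification as in step 7; the C2 centre is not involved.

Step 13
Reactants: 21 (2R,3R)-6-bromo-4-methoxy-2-(4-methoxyphenyl)-2,3-dihydro-1-benzofuran-3-carboxylic acid
Product: 22 1,3-dioxoisoindolin-2-yl (2R,3R)-6-bromo-4-methoxy-2-(4-methoxyphenyl)-2,3-dihydro-1-benzofuran-3-carboxylate
Conditions: N-hydroxyphthalimide, DIC, DMAP (cat.), CH2Cl2, rt
Reagents that add atoms: N-hydroxyphthalimide, O=C1c2ccccc2C(=O)N1O
Why: Carbodiimide esterification to the redox-active ester as in step 8.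

Step 14
Reactants: 22 1,3-dioxoisoindolin-2-yl (2R,3R)-6-bromo-4-methoxy-2-(4-methoxyphenyl)-2,3-dihydro-1-benzofuran-3-carboxylate; 16 (2S,3S)-6-bromo-2-(3,4-dimethoxyphenyl)-3-(3,5-dimethoxyphenyl)-4-methoxy-2,3-dihydro-1-benzofuran
Product: 25 (2R,3R)-6-bromo-3-[(2S,3S)-2-(3,4-dimethoxyphenyl)-3-(3,5-dimethoxyphenyl)-4-methoxy-2,3-dihydro-1-benzofuran-6-yl]-4-methoxy-2-(4-methoxyphenyl)-2,3-dihydro-1-benzofuran, via aryllithium 23 (not isolated), via diarylzinc 24 (not isolated)
Conditions: 16, t-BuLi (2 equiv), THF, −78 °C; ZnCl2 (0.5 equiv), MgBr2·OEt2, −78 °C to rt; then 22, Fe(acac)3 (20 mol%), dppBz (24 mol%), THF/toluene, rt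
Reagents that add atoms: none
Why: Bromine–lithium exchange at −78 °C is faster than any deprotonation of 16, and transmetalation gives the diarylzinc for the same iron-catalysed decarboxylative Negishi-type arylation as in step 9. The C3 radical from 22 is captured on the face away from ring D, which sets C3 as R (trans). The ring A bromide of 22 is inert to the iron catalyst and is kept for step 15.

Step 15
Reactants: 25 (2R,3R)-6-bromo-3-[(2S,3S)-2-(3,4-dimethoxyphenyl)-3-(3,5-dimethoxyphenyl)-4-methoxy-2,3-dihydro-1-benzofuran-6-yl]-4-methoxy-2-(4-methoxyphenyl)-2,3-dihydro-1-benzofuran; 26 4-methoxystyrene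
Product: 27 (2R,3R)-3-[(2S,3S)-2-(3,4-dimethoxyphenyl)-3-(3,5-dimethoxyphenyl)-4-methoxy-2,3-dihydro-1-benzofuran-6-yl]-4-methoxy-2-(4-methoxyphenyl)-6-[(E)-2-(4-methoxyphenyl)ethenyl]-2,3-dihydro-1-benzofuran
Conditions: Pd(OAc)2 (5 mol%), P(o-tol)3, Et3N, DMF, 100 °C
Reagents that add atoms: none
Why: Mizoroki–Heck coupling at an unhindered aryl bromide; syn insertion at the terminal carbon of the styrene and syn β-hydride elimination should give the E-stilbene, and no stereocentre is involved.

Step 16
Reactants: 27 (2R,3R)-3-[(2S,3S)-2-(3,4-dimethoxyphenyl)-3-(3,5-dimethoxyphenyl)-4-methoxy-2,3-dihydro-1-benzofuran-6-yl]-4-methoxy-2-(4-methoxyphenyl)-6-[(E)-2-(4-methoxyphenyl)ethenyl]-2,3-dihydro-1-benzofuran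
Product: 28 4-[(2S,3S)-3-(3,5-dihydroxyphenyl)-4-hydroxy-6-{(2R,3R)-4-hydroxy-2-(4-hydroxyphenyl)-6-[(E)-2-(4-hydroxyphenyl)ethenyl]-2,3-dihydro-1-benzofuran-3-yl}-2,3-dihydro-1-benzofuran-2-yl]benzene-1,2-diol (target)
Conditions: BBr3 (excess), CH2Cl2, −78 °C to rt; MeOH, then H2O
Reagents that add atoms: none
Why: Lewis-acid cleavage of all eight aryl methyl ethers (boron–oxygen complexation, bromide attack at methyl). C3 and C3' cannot ionise, so any reversible opening at C2 or C2' should return to the trans rings.

## Compound list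

1 | 4-bromo-2,6-dimethoxybenzaldehyde | COc1cc(Br)cc(OC)c1C=O | starting material
2 | 1-(4-bromo-2,6-dimethoxyphenyl)ethan-1-ol (racemic) | COc1cc(Br)cc(OC)c1C(C)O | intermediate
3 | 1-(4-bromo-2,6-dimethoxyphenyl)ethan-1-one | COc1cc(Br)cc(OC)c1C(C)=O | intermediate
4 | 1-(4-bromo-2-hydroxy-6-methoxyphenyl)ethan-1-one | COc1cc(Br)cc(O)c1C(C)=O | intermediate
5 | (E)-1-(4-bromo-2-hydroxy-6-methoxyphenyl)-3-(dimethylamino)prop-2-en-1-one | COc1cc(Br)cc(O)c1C(=O)/C=C/N(C)C | intermediate
6 | 7-bromo-5-methoxy-4H-chromen-4-one | COc1cc(Br)cc2occc(=O)c12 | intermediate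
7 | 3,4-dimethoxyphenylboronic acid | COc1ccc(B(O)O)cc1OC | starting material
8 | (2S)-7-bromo-2-(3,4-dimethoxyphenyl)-5-methoxy-2,3-dihydro-4H-chromen-4-one | COc1cc(Br)cc2O[C@H](c3ccc(OC)c(OC)c3)CC(=O)c12 | intermediate
9 | (2S)-7-bromo-2-(3,4-dimethoxyphenyl)-4,5-dimethoxy-2H-chromene | COc1cc(Br)cc2O[C@H](c3ccc(OC)c(OC)c3)C=C(OC)c12 | intermediate
10 | methyl (2S,3S)-6-bromo-2-(3,4-dimethoxyphenyl)-4-methoxy-2,3-dihydro-1-benzofuran-3-carboxylate | Brc1cc(OC)c2c(c1)O[C@H](c1ccc(OC)c(OC)c1)[C@H]2C(=O)OC | intermediate
11 | (2S,3S)-6-bromo-2-(3,4-dimethoxyphenyl)-4-methoxy-2,3-dihydro-1-benzofuran-3-carboxylic acid | Brc1cc(OC)c2c(c1)O[C@H](c1ccc(OC)c(OC)c1)[C@H]2C(=O)O | intermediate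
12 | 1,3-dioxoisoindolin-2-yl (2S,3S)-6-bromo-2-(3,4-dimethoxyphenyl)-4-methoxy-2,3-dihydro-1-benzofuran-3-carboxylate | Brc1cc(OC)c2c(c1)O[C@H](c1ccc(OC)c(OC)c1)[C@H]2C(=O)ON1C(=O)c2ccccc2C1=O | intermediate
13 | 1-bromo-3,5-dimethoxybenzene | COc1cc(Br)cc(OC)c1 | starting material
14 | (3,5-dimethoxyphenyl)magnesium bromide | COc1cc([Mg]Br)cc(OC)c1 | intermediate
15 | bis(3,5-dimethoxyphenyl)zinc | COc1cc([Zn]c2cc(OC)cc(OC)c2)cc(OC)c1 | intermediate
16 | (2S,3S)-6-bromo-2-(3,4-dimethoxyphenyl)-3-(3,5-dimethoxyphenyl)-4-methoxy-2,3-dihydro-1-benzofuran | Brc1cc(OC)c2c(c1)O[C@H](c1ccc(OC)c(OC)c1)[C@H]2c1cc(OC)cc(OC)c1 | intermediate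
17 | 4-methoxyphenylboronic acid | COc1ccc(B(O)O)cc1 | starting material
18 | (2R)-7-bromo-5-methoxy-2-(4-methoxyphenyl)-2,3-dihydro-4H-chromen-4-one | COc1cc(Br)cc2O[C@@H](c3ccc(OC)cc3)CC(=O)c12 | intermediate
19 | (2R)-7-bromo-4,5-dimethoxy-2-(4-methoxyphenyl)-2H-chromene | COc1cc(Br)cc2O[C@@H](c3ccc(OC)cc3)C=C(OC)c12 | intermediate
20 | methyl (2R,3R)-6-bromo-4-methoxy-2-(4-methoxyphenyl)-2,3-dihydro-1-benzofuran-3-carboxylate | Brc1cc(OC)c2c(c1)O[C@@H](c1ccc(OC)cc1)[C@@H]2C(=O)OC | intermediate
21 | (2R,3R)-6-bromo-4-methoxy-2-(4-methoxyphenyl)-2,3-dihydro-1-benzofuran-3-carboxylic acid | Brc1cc(OC)c2c(c1)O[C@@H](c1ccc(OC)cc1)[C@@H]2C(=O)O | intermediate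
22 | 1,3-dioxoisoindolin-2-yl (2R,3R)-6-bromo-4-methoxy-2-(4-methoxyphenyl)-2,3-dihydro-1-benzofuran-3-carboxylate | Brc1cc(OC)c2c(c1)O[C@@H](c1ccc(OC)cc1)[C@@H]2C(=O)ON1C(=O)c2ccccc2C1=O | intermediate
23 | [(2S,3S)-2-(3,4-dimethoxyphenyl)-3-(3,5-dimethoxyphenyl)-4-methoxy-2,3-dihydro-1-benzofuran-6-yl]lithium | [Li]c1cc(OC)c2c(c1)O[C@H](c1ccc(OC)c(OC)c1)[C@H]2c1cc(OC)cc(OC)c1 | intermediate
24 | bis[(2S,3S)-2-(3,4-dimethoxyphenyl)-3-(3,5-dimethoxyphenyl)-4-methoxy-2,3-dihydro-1-benzofuran-6-yl]zinc | [Zn](c1cc(OC)c2c(c1)O[C@H](c1ccc(OC)c(OC)c1)[C@H]2c1cc(OC)cc(OC)c1)c1cc(OC)c2c(c1)O[C@H](c1ccc(OC)c(OC)c1)[C@H]2c1cc(OC)cc(OC)c1 | intermediate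
25 | (2R,3R)-6-bromo-3-[(2S,3S)-2-(3,4-dimethoxyphenyl)-3-(3,5-dimethoxyphenyl)-4-methoxy-2,3-dihydro-1-benzofuran-6-yl]-4-methoxy-2-(4-methoxyphenyl)-2,3-dihydro-1-benzofuran | Brc1cc(OC)c2c(c1)O[C@@H](c1ccc(OC)cc1)[C@@H]2c1cc(OC)c2c(c1)O[C@H](c1ccc(OC)c(OC)c1)[C@H]2c1cc(OC)cc(OC)c1 | intermediate
26 | 4-methoxystyrene | C=Cc1ccc(OC)cc1 | starting material
27 | (2R,3R)-3-[(2S,3S)-2-(3,4-dimethoxyphenyl)-3-(3,5-dimethoxyphenyl)-4-methoxy-2,3-dihydro-1-benzofuran-6-yl]-4-methoxy-2-(4-methoxyphenyl)-6-[(E)-2-(4-methoxyphenyl)ethenyl]-2,3-dihydro-1-benzofuran | COc1ccc(/C=C/c2cc(OC)c3c(c2)O[C@@H](c2ccc(OC)cc2)[C@@H]3c2cc(OC)c3c(c2)O[C@H](c2ccc(OC)c(OC)c2)[C@H]3c2cc(OC)cc(OC)c2)cc1 | intermediate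
28 | 4-[(2S,3S)-3-(3,5-dihydroxyphenyl)-4-hydroxy-6-{(2R,3R)-4-hydroxy-2-(4-hydroxyphenyl)-6-[(E)-2-(4-hydroxyphenyl)ethenyl]-2,3-dihydro-1-benzofuran-3-yl}-2,3-dihydro-1-benzofuran-2-yl]benzene-1,2-diol | Oc1ccc(/C=C/c2cc(O)c3c(c2)O[C@@H](c2ccc(O)cc2)[C@@H]3c2cc(O)c3c(c2)O[C@H](c2ccc(O)c(O)c2)[C@H]3c2cc(O)cc(O)c2)cc1 | target

## Step count and risks

Total: 16 steps. Longest linear sequence: 12 steps (steps 1–9, then 14–16); the ring A branch (steps 10–13) joins at step 14.

Step 6 (key step). The oxidation may leave the intended channel. The peri methoxy group at C5 slows ketalisation, so the iodane may meet the free ketone enol and give dehydrogenation to the flavone or shift of the C2 aryl. The acid may reversibly open the benzylic O1–C2 bond next to the electron-rich ring E and erode the C2 configuration. The iodane may also oxidise the veratryl ring. The fallback sets out from 8 and returns at 10. Compound 8 is trifluoroacetylated at C3 at −78 °C (LiN(SiMe3)2, CF3CO2CH2CF3; the low temperature holds back ring opening of the enolate) to the 3-trifluoroacetyl flavanone F1, which is not isolated. Detrifluoroacetylative diazo transfer (MsN3, Et3N, H2O, MeCN) then gives the 3-diazoflavanone F2. Irradiation of F2 in MeOH triggers a Wolff rearrangement in which the same ring B carbon moves from C4 to C3 and the ketene is trapped by methanol. The ester mixture is equilibrated with NaOMe in MeOH to the trans ester 10.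

Step 11. The same failure modes as in step 6, with a higher chance of aryl shift and of ionisation at C2, because the 4-methoxyphenyl ring D is a better migrating and cation-stabilising group than ring E. The fallback sets out from 18 and returns at 20 by the same sequence: the 3-trifluoroacetyl flavanone F3 (not isolated), the 3-diazoflavanone F4, photochemical Wolff rearrangement in MeOH and base equilibration. In this pathway only a group on the carbonyl carbon can migrate, so ring D cannot compete.

Step 9. The stabilised benzylic C3' radical may dimerise or be reduced before the aryl-iron species captures it, or fragment by β-scission of the O1'–C2' bond. Aryl delivery may not be fully trans, and an undesired exchange at the ring B bromide would give oligomers. The fallback sets out from 12 and returns at 16 without a new isolated compound. It is a nickel-catalysed reductive cross-electrophile coupling of 12 with commercial 1-iodo-3,5-dimethoxybenzene in excess (NiBr2·dme, 4,4'-di-tert-butyl-2,2'-bipyridine, Zn, DMA, rt). The aryl iodide adds to zerovalent nickel much faster than the electron-rich ring B bromide, and the resulting aryl-nickel species traps the radical.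

Step 14. By design only one aryl group of the diarylzinc is transferred, so half of the ring B fragment is lost. Proton quench of the aryllithium, oxidative homocoupling of the arylzinc and slow capture of a hindered radical by a bulky aryl-iron species would lower the transfer further. The fallback sets out from 20 and 16 and returns at 27.
- Heck coupling of 20 with 26 gives methyl (2R,3R)-4-methoxy-2-(4-methoxyphenyl)-6-[(E)-2-(4-methoxyphenyl)ethenyl]-2,3-dihydro-1-benzofuran-3-carboxylate F5.
- Saponification gives the acid F6, and esterification with N-hydroxyphthalimide gives the redox-active ester F7.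
- Bromide 16 is converted into the aryl iodide F8 by copper-catalysed halogen exchange (CuI, N,N'-dimethylethylenediamine, NaI, dioxane, 110 °C).
- Nickel-catalysed reductive decarboxylative coupling of F7 with F8 in a one-to-one ratio (NiBr2·dme, 4,4'-di-tert-butyl-2,2'-bipyridine, Zn, DMA) gives 27 directly. No aryl bromide is present at that stage.

Step 16. Cleaving eight ethers needs long exposure to a strong Lewis acid. Cleavage may be incomplete, the benzylic O1–C2 and O1'–C2' bonds may open, HBr may add to the stilbene or start its cationic oligomerisation, and the catechol may oxidise in air during work-up. The fallback sets out from 25 and returns at 28, so that the stilbene never meets BBr3.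
- Compound 25 is demethylated with BBr3 to the heptaphenol bromide F9, which is peracetylated (Ac2O, pyridine) to the heptaacetate F10.
- Heck coupling of F10 with commercial 4-acetoxystyrene (Pd(OAc)2, P(o-tol)3, Et3N, DMF) gives the octaacetate F11.
- Methanolysis of F11 (K2CO3, MeOH, under argon, then mild acid) gives 28.

## Further compounds

F1 | step 6 | (2S)-7-bromo-2-(3,4-dimethoxyphenyl)-5-methoxy-3-(trifluoroacetyl)-2,3-dihydro-4H-chromen-4-one (C3 epimers or enol) | COc1cc(Br)cc2O[C@H](c3ccc(OC)c(OC)c3)C(C(=O)C(F)(F)F)C(=O)c12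
F2 | step 6 | (2R)-7-bromo-3-diazo-2-(3,4-dimethoxyphenyl)-5-methoxy-2,3-dihydro-4H-chromen-4-one (same spatial arrangement at C2 as in 8; the descriptor changes with the priorities) | COc1cc(Br)cc2O[C@H](c3ccc(OC)c(OC)c3)C(=[N+]=[N-])C(=O)c12
F3 | step 11 | (2R)-7-bromo-5-methoxy-2-(4-methoxyphenyl)-3-(trifluoroacetyl)-2,3-dihydro-4H-chromen-4-one (C3 epimers or enol) | COc1cc(Br)cc2O[C@@H](c3ccc(OC)cc3)C(C(=O)C(F)(F)F)C(=O)c12
F4 | step 11 | (2S)-7-bromo-3-diazo-5-methoxy-2-(4-methoxyphenyl)-2,3-dihydro-4H-chromen-4-one (same spatial arrangement at C2 as in 18) | COc1cc(Br)cc2O[C@@H](c3ccc(OC)cc3)C(=[N+]=[N-])C(=O)c12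
F0 | step 9 | none | none
F5 | step 14 | methyl (2R,3R)-4-methoxy-2-(4-methoxyphenyl)-6-[(E)-2-(4-methoxyphenyl)ethenyl]-2,3-dihydro-1-benzofuran-3-carboxylate | COc1ccc(/C=C/c2cc(OC)c3c(c2)O[C@@H](c2ccc(OC)cc2)[C@@H]3C(=O)OC)cc1
F6 | step 14 | (2R,3R)-4-methoxy-2-(4-methoxyphenyl)-6-[(E)-2-(4-methoxyphenyl)ethenyl]-2,3-dihydro-1-benzofuran-3-carboxylic acid | COc1ccc(/C=C/c2cc(OC)c3c(c2)O[C@@H](c2ccc(OC)cc2)[C@@H]3C(=O)O)cc1
F7 | step 14 | 1,3-dioxoisoindolin-2-yl (2R,3R)-4-methoxy-2-(4-methoxyphenyl)-6-[(E)-2-(4-methoxyphenyl)ethenyl]-2,3-dihydro-1-benzofuran-3-carboxylate | COc1ccc(/C=C/c2cc(OC)c3c(c2)O[C@@H](c2ccc(OC)cc2)[C@@H]3C(=O)ON2C(=O)c4ccccc4C2=O)cc1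
F8 | step 14 | (2S,3S)-2-(3,4-dimethoxyphenyl)-3-(3,5-dimethoxyphenyl)-6-iodo-4-methoxy-2,3-dihydro-1-benzofuran | Ic1cc(OC)c2c(c1)O[C@H](c1ccc(OC)c(OC)c1)[C@H]2c1cc(OC)cc(OC)c1
F9 | step 16 | 4-[(2S,3S)-6-{(2R,3R)-6-bromo-4-hydroxy-2-(4-hydroxyphenyl)-2,3-dihydro-1-benzofuran-3-yl}-3-(3,5-dihydroxyphenyl)-4-hydroxy-2,3-dihydro-1-benzofuran-2-yl]benzene-1,2-diol | Brc1cc(O)c2c(c1)O[C@@H](c1ccc(O)cc1)[C@@H]2c1cc(O)c2c(c1)O[C@H](c1ccc(O)c(O)c1)[C@H]2c1cc(O)cc(O)c1
F10 | step 16 | heptaacetate of F9 (all seven phenols acetylated; 2R,3R and 2'S,3'S) | Brc1cc(OC(C)=O)c2c(c1)O[C@@H](c1ccc(OC(C)=O)cc1)[C@@H]2c1cc(OC(C)=O)c2c(c1)O[C@H](c1ccc(OC(C)=O)c(OC(C)=O)c1)[C@H]2c1cc(OC(C)=O)cc(OC(C)=O)c1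
F11 | step 16 | octaacetate of 28 (all eight phenols acetylated; E-alkene; 2R,3R and 2'S,3'S) | CC(=O)Oc1ccc(/C=C/c2cc(OC(C)=O)c3c(c2)O[C@@H](c2ccc(OC(C)=O)cc2)[C@@H]3c2cc(OC(C)=O)c3c(c2)O[C@H](c2ccc(OC(C)=O)c(OC(C)=O)c2)[C@H]3c2cc(OC(C)=O)cc(OC(C)=O)c2)cc1
A1 | alternative 1 | bis(dihydrobenzofuran) tetramethyl ether (ring C, ring E C3 and ring F oxygens methylated; 2R,3R and 2'S,3'S) | COc1ccc(/C=C/c2cc(O)c3c(c2)O[C@@H](c2ccc(O)cc2)[C@@H]3c2cc(O)c3c(c2)O[C@H](c2ccc(O)c(OC)c2)[C@H]3c2cc(OC)cc(OC)c2)cc1
A2 | alternative 1 | open-chain bis(4-hydroxybenzyl) hexaphenol, the substrate of the double quinone methide cyclisation | COc1ccc(/C=C/c2cc(O)c(c(O)c2)[C@H](Cc2ccc(O)cc2)c2cc(O)c(c(O)c2)[C@@H](Cc2ccc(O)c(OC)c2)c2cc(OC)cc(OC)c2)cc1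
A3 | alternative 2 | ring A resorcinol mono(triisopropylsilyl) ether with the open C2–C3 chain (C2 as tert-butyldimethylsilyl ether) | COc1ccc(/C=C/c2cc(O)c(c(O[Si](C(C)C)(C(C)C)C(C)C)c2)[C@H]([C@@H](O[Si](C)(C)C(C)(C)C)c2ccc(OC)cc2)c2cc(OC)c3c(c2)O[C@H](c2ccc(OC)c(OC)c2)[C@H]3c2cc(OC)cc(OC)c2)cc1
A4 | alternative 2 | 3-[(E)-2-(4-methoxyphenyl)ethenyl]cyclobut-2-en-1-one | O=C1C=C(/C=C/c2ccc(OC)cc2)C1
A5 | alternative 2 | triisopropylsilyl ynol ether carrying the C2–C3 chain and the ring B unit | CC(C)[Si](C(C)C)(C(C)C)OC#C[C@H]([C@@H](O[Si](C)(C)C(C)(C)C)c1ccc(OC)cc1)c1cc(OC)c2c(c1)O[C@H](c1ccc(OC)c(OC)c1)[C@H]2c1cc(OC)cc(OC)c1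
A6 | alternative 3 | bis(dihydrobenzofuran) heptamethyl ether with a pinacol boronate at C4' | COc1ccc(/C=C/c2cc(OC)c3c(c2)O[C@@H](c2ccc(OC)cc2)[C@@H]3c2cc(B4OC(C)(C)C(C)(C)O4)c3c(c2)O[C@H](c2ccc(OC)c(OC)c2)[C@H]3c2cc(OC)cc(OC)c2)cc1
A7 | alternative 3 | diyne: ethynyl ether of the C2' carbinol tethered to the C3' alkynyl pinacol boronate | C#CO[C@H](c1ccc(OC)c(OC)c1)[C@H](C#CB1OC(C)(C)C(C)(C)O1)c1cc(OC)cc(OC)c1
A8 | alternative 3 | (2R,3R)-3-ethynyl-4-methoxy-2-(4-methoxyphenyl)-6-[(E)-2-(4-methoxyphenyl)ethenyl]-2,3-dihydro-1-benzofuran (spatial arrangement as in the target) | COc1ccc(/C=C/c2cc(OC)c3c(c2)O[C@@H](c2ccc(OC)cc2)[C@@H]3C#C)cc1
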